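**Retrosynthetic overview**
1. Target 17 ⇐ bis-silyl ether 16 (desilylation) ⇐ hydroxy lactone 14 + benzyl bromide 7 (trans-selective enolate alkylation, sets C3).
2. 14 ⇐ keto lactone 13 (reagent-controlled ketone reduction, sets the carbinol centre).
3. 13 ⇐ 3-aroylcyclobutanone 12 by enantioselective Baeyer–Villiger ring expansion (four- to five-membered ring, sets C4). The lactone is the only ring made; the arene and cyclobutane rings are bought.
4. 12 ⇐ 3-oxocyclobutane-1-carboxylic acid 8 + aryl bromide 4 (acyl Negishi coupling); 7 ⇐ 4 (Grignard/formaldehyde, then Appel).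
5. 4 ⇐ catechol 1 (mono-methylation, para-bromination, silylation).

In step 6, whichever ligand enantiomer delivers the (R)-lactone is meant; the first run shows the sense, and nothing else changes with the choice.

**Route**

Step 1
Reactants: 1 catechol (benzene-1,2-diol)
Product: 2 guaiacol (2-methoxyphenol)
Conditions: catechol (2.0 equiv), MeI (1.0 equiv), K2CO3 (1.0 equiv), acetone, reflux
Reagents that add atoms: iodomethane, CI
Why: Williamson mono-O-methylation, where excess catechol with one equivalent of base and MeI favours the monoether, and water-soluble catechol and base-insoluble veratrole are removed by extraction.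

Step 2
Reactants: 2 guaiacol
Product: 4 (4-bromo-2-methoxyphenoxy)triisopropylsilane, via 4-bromo-2-methoxyphenol 3 (not isolated)
Conditions: NBS (1.0 equiv), DMF, 0 °C → rt; then imidazole (2.5 equiv), iPr3SiCl (1.3 equiv), rt, same pot
Reagents that add atoms: N-bromosuccinimide, O=C1CCC(=O)N1Br; chlorotriisopropylsilane, CC(C)[Si](Cl)(C(C)C)C(C)C
Why: electrophilic aromatic bromination goes para to the free OH (the stronger director), and the phenol is then silylated in the same DMF solution under standard imidazole conditions.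

Step 3
Reactants: 4 (4-bromo-2-methoxyphenoxy)triisopropylsilane
Product: 6 [3-methoxy-4-(triisopropylsilyloxy)phenyl]methanol, via arylmagnesium bromide 5 (not isolated)
Conditions: Mg, I2 (cat.), THF, 50 °C; then (CH2O)n (3 equiv), 0 °C → rt; H2O
Reagents that add atoms: formaldehyde (from paraformaldehyde), C=O
Why: Grignard formation and addition to formaldehyde gives the benzylic alcohol; the aryl silyl ether is inert to the arylmagnesium reagent.

Step 4
Reactants: 6 [3-methoxy-4-(triisopropylsilyloxy)phenyl]methanol
Product: 7 [4-(bromomethyl)-2-methoxyphenoxy]triisopropylsilane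
Conditions: CBr4 (1.2 equiv), PPh3 (1.2 equiv), CH2Cl2, 0 °C; used at once
Reagents that add atoms: carbon tetrabromide, BrC(Br)(Br)Br
Why: Appel bromination is neutral, so the silyl ether survives and the electron-rich benzylic bromide is not ionised.

Step 5
Reactants: 8 3-oxocyclobutane-1-carboxylic acid; 4 (4-bromo-2-methoxyphenoxy)triisopropylsilane
Product: 12 3-[3-methoxy-4-(triisopropylsilyloxy)benzoyl]cyclobutan-1-one, via 3-oxocyclobutane-1-carbonyl chloride 9 (not isolated), via aryllithium 10 (not isolated), via arylzinc chloride 11 (not isolated)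
Conditions: 8, (COCl)2 (1.2 equiv), DMF (cat.), CH2Cl2, 0 °C → rt, evaporate; separately 4, n-BuLi (1.05 equiv), THF, −78 °C, then ZnCl2 (1.2 equiv), −78 → 0 °C; combine, Pd(PPh3)4 (3 mol %, zerovalent palladium), THF, 0 °C → rt
Reagents that add atoms: none
Why: Negishi acylation, in which bromine–lithium exchange on 4 at −78 °C (the aryl silyl ether is inert and lithium sits para to the silyloxy group, so no silyl migration) and transmetalation to zinc give an arylzinc that couples with the acid chloride under zerovalent palladium but does not add to the free cyclobutanone, so no ketone protection is needed.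

Step 6
Reactants: 12 3-[3-methoxy-4-(triisopropylsilyloxy)benzoyl]cyclobutan-1-one
Product: 13 (R)-4-[3-methoxy-4-(triisopropylsilyloxy)benzoyl]dihydrofuran-2(3H)-one
Conditions: Sc(OTf)3 (5 mol %), ligand L (6 mol %; L = the appropriate enantiomer of C2-symmetric 1,3-bis[2-(2,4,6-triisopropylphenylcarbamoyl)piperidin-1-yl]propane N,N′-dioxide), mCPBA (1.1 equiv), EtOAc, −20 °C
Reagents that add atoms: 3-chloroperoxybenzoic acid (mCPBA), OOC(=O)c1cccc(Cl)c1
Why: Proposed new method: a catalytic enantioselective desymmetrising Baeyer–Villiger ring expansion of a 3-acylcyclobutanone, a substrate class on which it has not been shown; the trivalent scandium/N,N′-dioxide complex binds the strained ketone, mCPBA adds to give a metal-bound Criegee adduct, and only the enantiotopic ring CH2 that can lie antiperiplanar to the O–O bond inside the ligand pocket (flat aroyl group pseudo-equatorial, away from the triisopropylanilide wall) migrates, which with the chosen ligand enantiomer sets C4 as R, while ring strain makes the cyclobutanone react far faster than the aryl ketone and the near-neutral, cold conditions do not enolise the new ketone α-centre; the closest known reaction type is the scandium/N,N′-dioxide- or chiral-phosphoric-acid-catalysed desymmetrising Baeyer–Villiger oxidation of 3-aryl- and 3-benzylcyclobutanones.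

Step 7
Reactants: 13 (R)-4-[3-methoxy-4-(triisopropylsilyloxy)benzoyl]dihydrofuran-2(3H)-one
Product: 14 (R)-4-[(S)-hydroxy(3-methoxy-4-(triisopropylsilyloxy)phenyl)methyl]dihydrofuran-2(3H)-one
Conditions: (R)-2-methyl-CBS-oxazaborolidine [(R)-1-methyl-3,3-diphenyltetrahydro-1H,3H-pyrrolo[1,2-c][1,3,2]oxazaborole] (20 mol %), BH3·SMe2 (0.7 equiv), THF, −30 °C; MeOH quench, aqueous work-up
Reagents that add atoms: none
Why: Corey–Bakshi–Shibata reduction under reagent control, where the (R)-catalyst with aryl as the large group gives the (S)-carbinol, the base-free conditions leave the lactone and the ketone α-centre untouched, and any minor enantiomer of 13 becomes a diastereomer that is removed by chromatography.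

Step 8
Reactants: 14 (R)-4-[(S)-hydroxy(3-methoxy-4-(triisopropylsilyloxy)phenyl)methyl]dihydrofuran-2(3H)-one; 7 [4-(bromomethyl)-2-methoxyphenoxy]triisopropylsilane
Product: 16 (3R,4R)-4-[(S)-hydroxy(3-methoxy-4-(triisopropylsilyloxy)phenyl)methyl]-3-[3-methoxy-4-(triisopropylsilyloxy)benzyl]dihydrofuran-2(3H)-one, via dilithium alkoxide enolate 15 (not isolated)
Conditions: LiN(SiMe3)2 (2.3 equiv), THF, −78 °C (14 added to the base); then 7 (1.2 equiv), −78 → −40 °C; AcOH, −78 °C
Reagents that add atoms: none
Why: dianion (alkoxide/enolate) alkylation of the Fráter–Seebach type, where the benzyl bromide attacks the enolate face anti to the bulky C4 substituent to give the 3,4-trans (3R) lactone, and adding 14 to excess base at −78 °C enolises the lactone before the alkoxide can translactonise.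

Step 9
Reactants: 16 (3R,4R)-4-[(S)-hydroxy(3-methoxy-4-(triisopropylsilyloxy)phenyl)methyl]-3-[3-methoxy-4-(triisopropylsilyloxy)benzyl]dihydrofuran-2(3H)-one
Product: 17 (3R,4R)-4-[(S)-hydroxy(4-hydroxy-3-methoxyphenyl)methyl]-3-(4-hydroxy-3-methoxybenzyl)dihydrofuran-2(3H)-one
Conditions: Bu4NF (2.5 equiv), AcOH (3 equiv), THF, 0 °C
Reagents that add atoms: none
Why: fluoride cleavage of the two aryl silyl ethers, buffered with acetic acid so that the acid-labile para-hydroxybenzylic alcohol and the base-labile lactone and C3 centre are not disturbed.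

**Compound list**
1 | catechol (benzene-1,2-diol) | Oc1ccccc1O | starting material
2 | guaiacol (2-methoxyphenol) | COc1ccccc1O | intermediate
3 | 4-bromo-2-methoxyphenol | COc1cc(Br)ccc1O | intermediate
4 | (4-bromo-2-methoxyphenoxy)triisopropylsilane | COc1cc(Br)ccc1O[Si](C(C)C)(C(C)C)C(C)C | intermediate
5 | [3-methoxy-4-(triisopropylsilyloxy)phenyl]magnesium bromide | COc1cc([Mg]Br)ccc1O[Si](C(C)C)(C(C)C)C(C)C | intermediate
6 | [3-methoxy-4-(triisopropylsilyloxy)phenyl]methanol | COc1cc(CO)ccc1O[Si](C(C)C)(C(C)C)C(C)C | intermediate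
7 | [4-(bromomethyl)-2-methoxyphenoxy]triisopropylsilane | COc1cc(CBr)ccc1O[Si](C(C)C)(C(C)C)C(C)C | intermediate
8 | 3-oxocyclobutane-1-carboxylic acid | O=C1CC(C1)C(=O)O | starting material
9 | 3-oxocyclobutane-1-carbonyl chloride | O=C1CC(C1)C(Cl)=O | intermediate
10 | [3-methoxy-4-(triisopropylsilyloxy)phenyl]lithium | COc1cc([Li])ccc1O[Si](C(C)C)(C(C)C)C(C)C | intermediate
11 | [3-methoxy-4-(triisopropylsilyloxy)phenyl]zinc chloride | COc1cc([Zn]Cl)ccc1O[Si](C(C)C)(C(C)C)C(C)C | intermediate
12 | 3-[3-methoxy-4-(triisopropylsilyloxy)benzoyl]cyclobutan-1-one | COc1cc(C(=O)C2CC(=O)C2)ccc1O[Si](C(C)C)(C(C)C)C(C)C | intermediate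
13 | (R)-4-[3-methoxy-4-(triisopropylsilyloxy)benzoyl]dihydrofuran-2(3H)-one | O=C1OC[C@@H](C1)C(=O)c1ccc(O[Si](C(C)C)(C(C)C)C(C)C)c(OC)c1 | intermediate
14 | (R)-4-[(S)-hydroxy(3-methoxy-4-(triisopropylsilyloxy)phenyl)methyl]dihydrofuran-2(3H)-one | O=C1OC[C@@H](C1)[C@H](O)c1ccc(O[Si](C(C)C)(C(C)C)C(C)C)c(OC)c1 | intermediate
15 | dilithium alkoxide enolate of 14 (lithium benzylic alkoxide, lithium lactone enolate) | [Li]OC1=C[C@H](CO1)[C@H](O[Li])c1ccc(O[Si](C(C)C)(C(C)C)C(C)C)c(OC)c1 | intermediate
16 | (3R,4R)-4-[(S)-hydroxy(3-methoxy-4-(triisopropylsilyloxy)phenyl)methyl]-3-[3-methoxy-4-(triisopropylsilyloxy)benzyl]dihydrofuran-2(3H)-one | COc1cc(C[C@H]2C(=O)OC[C@@H]2[C@H](O)c2ccc(O[Si](C(C)C)(C(C)C)C(C)C)c(OC)c2)ccc1O[Si](C(C)C)(C(C)C)C(C)C | intermediate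
17 | (3R,4R)-4-[(S)-hydroxy(4-hydroxy-3-methoxyphenyl)methyl]-3-(4-hydroxy-3-methoxybenzyl)dihydrofuran-2(3H)-one | COc1cc(C[C@H]2C(=O)OC[C@@H]2[C@H](O)c2ccc(O)c(OC)c2)ccc1O | target

**Totals**
Total step count: 9. Longest linear sequence: 7 (steps 1, 2, 5, 6, 7, 8, 9); the side branch to bromide 7 is steps 3 and 4.

**Steps most likely to fail, and fallbacks**

Step 6 (the proposed new ring expansion). The risks are low enantioselectivity with an acyl rather than aryl group at C3, and erosion of the new ketone α-centre. The fallback uses known chemistry, sets out from 12 and comes back at 14. Compound 12 is ring-expanded with mCPBA in CH2Cl2 at 0 °C, a standard Baeyer–Villiger oxidation in which either ring CH2 gives the same constitution, to racemic 4-[3-methoxy-4-(triisopropylsilyloxy)benzoyl]dihydrofuran-2(3H)-one F1. The racemate is then reduced with the same (R)-CBS catalyst and BH3·SMe2. Reagent control turns the two enantiomers into two diastereomers, 14 and (S)-4-[(S)-hydroxy(3-methoxy-4-(triisopropylsilyloxy)phenyl)methyl]dihydrofuran-2(3H)-one F2, which are separated by chromatography. This caps the yield of 14 at half.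

Step 7 (catalyst-controlled reduction next to a stereocentre). The risks are a mismatched pairing, or the branched lactone carbon competing with the aryl group as the large substituent. The fallback sets out from 13 and comes back at 14, and replaces asymmetric catalysis by separation and recycling. Ketone 13 is reduced without stereocontrol using NaBH4 in THF/MeOH at −40 °C, giving 14 together with its carbinol epimer (R)-4-[(R)-hydroxy(3-methoxy-4-(triisopropylsilyloxy)phenyl)methyl]dihydrofuran-2(3H)-one F3. The two are separated by chromatography. F3 is oxidised back to 13 with Dess–Martin periodinane in CH2Cl2 and resubmitted.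

Step 8 (alkylation with the carbinol unprotected). The risks are translactonisation through the lithium alkoxide before enolisation, and O-benzylation. The fallback sets out from 14 and comes back at 17, and masks the alcohol. Compound 14 is silylated with Et3SiCl and imidazole in CH2Cl2 to (R)-4-[(S)-(3-methoxy-4-(triisopropylsilyloxy)phenyl)(triethylsilyloxy)methyl]dihydrofuran-2(3H)-one F4. F4 is alkylated as a simple mono-enolate with LiN(SiMe3)2 (1.1 equiv) and 7 in THF at −78 °C to (3R,4R)-3-[3-methoxy-4-(triisopropylsilyloxy)benzyl]-4-[(S)-(3-methoxy-4-(triisopropylsilyloxy)phenyl)(triethylsilyloxy)methyl]dihydrofuran-2(3H)-one F5. Buffered Bu4NF/AcOH in THF then removes all three silyl groups in one operation to give 17. This costs one step.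

**Further compounds**
F1 | step 6 | racemic 4-[3-methoxy-4-(triisopropylsilyloxy)benzoyl]dihydrofuran-2(3H)-one | COc1cc(C(=O)C2COC(=O)C2)ccc1O[Si](C(C)C)(C(C)C)C(C)C
F2 | step 6 | (S)-4-[(S)-hydroxy(3-methoxy-4-(triisopropylsilyloxy)phenyl)methyl]dihydrofuran-2(3H)-one | O=C1OC[C@H](C1)[C@H](O)c1ccc(O[Si](C(C)C)(C(C)C)C(C)C)c(OC)c1
F3 | step 7 | (R)-4-[(R)-hydroxy(3-methoxy-4-(triisopropylsilyloxy)phenyl)methyl]dihydrofuran-2(3H)-one | O=C1OC[C@@H](C1)[C@@H](O)c1ccc(O[Si](C(C)C)(C(C)C)C(C)C)c(OC)c1
F4 | step 8 | (R)-4-[(S)-(3-methoxy-4-(triisopropylsilyloxy)phenyl)(triethylsilyloxy)methyl]dihydrofuran-2(3H)-one | O=C1OC[C@@H](C1)[C@H](O[Si](CC)(CC)CC)c1ccc(O[Si](C(C)C)(C(C)C)C(C)C)c(OC)c1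
F5 | step 8 | (3R,4R)-3-[3-methoxy-4-(triisopropylsilyloxy)benzyl]-4-[(S)-(3-methoxy-4-(triisopropylsilyloxy)phenyl)(triethylsilyloxy)methyl]dihydrofuran-2(3H)-one | COc1cc(C[C@H]2C(=O)OC[C@@H]2[C@H](O[Si](CC)(CC)CC)c2ccc(O[Si](C(C)C)(C(C)C)C(C)C)c(OC)c2)ccc1O[Si](C(C)C)(C(C)C)C(C)C
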